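Readings and results were generated by integration from invented constants; scatter was added.

The vessel is closed and stirred, and nothing enters it unless we add it. Cedar is the flask in question; alder is an earlier flask, colder and with more free enzyme.

| setting | cedar | alder | flask |
|---|---|---|---|
| starting material | 0.025 M | 0.025 M | 0.025 M |
| protic impurity | 5 mM | 5 mM | 5.00 mM |
| free enzyme | 2.5 µM | 3.8 µM | 2.5 µM |
| temperature | 25 °C | 10 °C | 25 °C |
| remark | the very flask that is asked about, followed so far | run made earlier |  |
| time |  |  | 8.0 d |

- cedar (time / d: target / %, starting material / %): 1.25: 64, 17; 2.50: 71, 9; 4.00: 72, 9; 5.00: 71, 10; 6.00: 70, 8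
- alder (time / d: target / %, starting material / %): 1.04: 37, 47; 2.50: 55, 26; 5.00: 69, 11; 8.00: 78, 5; 12.0: 80, 0

(readings scatter by 1.5 percentage points)

- south: change nothing and wait 2.5 d more
- north-east: at 8.0 d raise the temperature by 20 K, then wait 2.5 d
- north-west: at 8.0 d take out 90% of the target then present, then wait 2.5 d
- south-west: at 8.0 d add free enzyme, 100% of the amount charged, then wait 2.5 d

- target taken out counts as made
- additions bring no volume worth counting

* target, in percent of the starting material first charged, at 8.0 d
* which option adds most target ("none" when 2 percentage points or less is all one gets) (south / north-east / north-west / south-west / none)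
* target present, with what was taken out counted in, in percent of the starting material first charged, after north-east
* target present, with what was taken out counted in, in percent of the starting material first charged, after south-west

**What do the cedar readings say?** From 2.50 d on they stand still within their scatter of 1.5 percentage points. Target averages 71.0% and starting material 9.00%, so I commit to 71.0% at 8.0 d.

**Where is the rest of the charge?** The gap is 20.0%, and the protic impurity was charged at 20.0% of the starting material. I take it that the impurity consumes its equal of starting material.

**Why does cedar stop with starting material left: equilibrium or dead enzyme?** The cedar readings show a standstill, and either would give one. In alder, ln[starting material] falls by 0.406 /d early and by 0.263 /d between 5.00 d and 8.00 d, slower as read, yet it reads 0% at 12.0 d. I bet on a dying enzyme.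

**What can you carry from that?** Suppose [starting material] falls at a rate proportional to itself times [free enzyme] (pseudo-first-order at any moment), and [free enzyme] decays in proportion to itself. Divide one rate by the other and time drops out. Cedar's dose gives ln((71.0% + 9.00%) / 9.00%) = 2.18. I call this the reach of a dose: the natural logarithm of the factor by which one dose cuts the starting material before it dies.

**But fresh enzyme meets 9.00% starting material, not 80.0%. Does the reach hold?** On the supposition above it is a factor, not an amount, so I apply it as it stands. By this reckoning a second equal dose takes 9.00% to 1.01%, which brings target to 79.0%. That gain of 8 points exceeds the margin of 2 points. If my bet on a dying enzyme holds, waiting, heating and taking out target find no working enzyme at 8.0 d, so I expect nothing from them, and north-east stays at 71.0%.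

The forecast gives 71% (69.5% to 72.5%), south-west as best, 71% after north-east and 78.5% after south-west, just under my 79.0%, and says “I read this as enzyme death”.

The flask gives 72.0% at 8.0 d, 72.0% after north-east and 80.0% after south-west; south-west adds 8 points, and waiting adds 0 points.

    free enzyme → unfolded enzyme (k = 0.00369 /h, Ea = 273 kJ/mol)
    starting material + free enzyme ⇌ complex (K = 268 /M, k = 6.09 × 10⁶ /M/h, Ea = 38.0 kJ/mol, ΔH = −44.0 kJ/mol)
    complex → free enzyme + target (k = 853 /h, Ea = 68.0 kJ/mol)
    free enzyme → spent catalyst A (k = 0.0809 /h, Ea = 106 kJ/mol)
    starting material + protic impurity → quenched substrate (k = 27.5 /M/h, Ea = 63.0 kJ/mol)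
    2 complex → spent catalyst B (k = 45900 /M/h, Ea = 51.0 kJ/mol)
    (constants at 25 °C)

At 8.00 d the flask holds 8.00% starting material beside 72.0% target, a reach of 2.30. Its slowest mode has a half-life of 0.525 d against the 8.0 d waited, and target still reads 72.0% at 80.0 d. Applied to the second dose in this flask, that reach leaves 0.802% starting material and 79.2% target, where south-west gives 80.0%. The repeat at 40 °C holds 46.7% starting material beside 33.3% target at 8.00 d, a smaller reach of 0.538.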